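A one-step world holds one product at a fixed share, but in the autumn run the share of Q in Q plus D falls from 61.7% at 0.833 h to 28.2% at 10.0 h, so the flask's ledger has to be kept in time.

| flask | J | Z | L | remark | time |
|---|---|---|---|---|---|
| autumn | 0.010 M | 0.54 equiv | 0.1 mol% | run made earlier |  |
| spring | 0.010 M | 1.2 equiv | 0.1 mol% | run made earlier |  |
| flask | 0.010 M | 0.800 equiv | 0.1 mol% |  | 8.0 h |

| run | time / h | Q / % | D / % | J / % |
|---|---|---|---|---|
| autumn | 0.833 | 7.4 | 4.6 | 60.6 |
| autumn | 2.00 | 11.9 | 14.6 | 32.9 |
| autumn | 4.00 | 13.8 | 27.2 | 14.6 |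
| autumn | 10.0 | 14.9 | 37.9 | 6.3 |
| spring | 1.33 | 20.9 | 16.7 | 38.3 |
| spring | 3.00 | 27.8 | 36.7 | 14.3 |
| spring | 6.00 | 30.5 | 53.5 | 3.1 |
| spring | 10.0 | 30.3 | 62.9 | 1.0 |

(readings scatter by 0.3 percentage points)

- share of Q in Q plus D at 10 min
- share of Q in Q plus D at 8.0 h
- which of Q and D there is more of at 8.0 h

- the numbers in the tables scatter by 0.3 percentage points (one standard deviation)

1. The accounts. Z is the limiting reagent of the flask, at 0.800 equiv. In the autumn run, Q plus D reaches 52.8% of J against 0.54 equiv of Z, which reads as one Z per Q or D. So Z has 3 entries: Q, D and left over.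

2. The early end. At 0.833 h in the autumn run, 27.4% of J is missing from the readings and sits in an unseen pool, taken here as the source of D. While that pool fills, D per Q is taken to grow in step with time. The lag rate g, D per Q divided by time at the earliest reading, reads 0.746 /h. Taking g as the same for the flask, this reckoning puts the share at 10 min at 88.9%, and Q and D level near 1.34 h.

3. The late end. At 10.0 h the share reads 28.2% in the autumn run and 32.5% in the spring run. A line in equivalents between these two shares gives 29.9%, a share for 10.0 h carried over to the flask at 8.0 h, so this reckoning has the flask holding less Q than D.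

4. The forecast, reasoning that “each Q and each D consumes one Z”, gives a share of 88.5% at 10 min and 31.2% at 8.0 h, with D ahead.

The flask gives 88.5% at 10 min and 30.2% at 8.0 h, with D ahead at 49.2% against 21.2% of Q, so the forecast holds. Q and D stand level at 1.59 h, later than the 1.34 h from g.

    J + Z → Q (k = 0.00660 /M/s)
    J + L ⇌ L + E (K = 7.10, k = 14.0 /M/s)
    Z + L + E → L + D (k = 2100 /M²/s)
    D → X (k = 1.60 × 10⁻⁷ /s)

The unseen pool is E. L stands in both the step that fills E and the step that empties it, so g is taken with the square of the loading. For the neighbouring flask with 0.04 mol% of L, its other charges unchanged, that gives 0.119 /h and a share of 98.1% at 10 min. That flask gives 97.9%.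

All runs are simulated from invented constants.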